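## The problem

3β-Acetoxy-agathic acid (28) is a trans-decalin (ring A = C1–C5 and C10, ring B = C5–C10) with five stereocentres, C3, C4, C5, C9 and C10. C4 and C10 are quaternary and 1,3-related, and the C19 carboxyl on C4 is axial, on the face of the C10 methyl. Ring B carries the exocyclic C8=C17 methylene and, on C9, an equatorial five-carbon chain ending in an (E)-trisubstituted 2-enoic acid (C13=C14, C15). Only C10 has to be set in the absolute sense, because its axial methyl can then direct C5 (axial protonation in a dissolving-metal reduction), C4 (enolate alkylation on the opposite face), C3 (axial hydride delivery) and C9 (protonation of a C8 enol from the open α face). Three groups restrict the chemistry: the 1,1-disubstituted alkene migrates into the ring under acid, the enoate does not survive dissolving metal, and the C3 acetate must outlast the liberation of two carboxylic acids, of which C19 is too hindered for ordinary saponification, so the order of events and the final unmasking are part of the design. The enabling feature lies in ring A: O3 is para to the methyl-bearing C10 and ortho to C4, which carries C19, and C5 carries the first carbon of ring B. This is a 5-methylsalicylate with a side chain on the carbon between ester and methyl, and bonding a nucleophilic C9 at the end of that chain to C10 converts the arene into ring A, closes ring B and creates the quaternary centre in one step.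

## Retrosynthesis

**Unmasking the acids (28 from 27).** The two carboxyl O–H bonds are traced back to allyl esters in 27. Methyl esters would need hydroxide or thiolate at the end, which would remove the acetate or add to the enoate, and tert-butyl esters would need acid, which endangers the C8=C17 alkene. The forward step must cleave both esters under neutral conditions regardless of the hindrance at C19, which a zerovalent palladium deallylation does because it attacks the allyl group and not the acyl carbon.

**The methylene (27 from 26).** The C8=C17 bond is cut to the C8 ketone 26. Dehydrating a tertiary C8 alcohol would give endocyclic isomers, whereas carbonyl methylenation is regiospecific. The reagent must be non-basic, because C9 is an enolizable stereocentre and four ester groups are present.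

**Enoate and loss of the C9 carboxyl (26 from 24, 24 from 21 and 22).** The C9–CO2 bond and the C13=C14 bond are cut in that order. Olefination of the methyl ketone 21 with phosphonate 22 is placed before decarboxylation because, as long as C9 is quaternary, the C8 ketone is too shielded to be olefinated and has no C9 hydrogen to lose, so the methyl ketone is the only carbonyl that the phosphonate anion can reach. The C9 ester is tert-butyl so that acid removes it while allyl esters and acetate stay, and the decarboxylation ends with protonation of C9 on the α face, which sets the equatorial chain.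

**The side chain on C9 (21 from 19 and 20).** The C9–C11 bond is cut to β-keto ester 19 and methyl vinyl ketone (20). Alkylation with a 3-oxobutyl halide would be slower at this congested carbon and prone to O-alkylation. The conjugate addition brings C11, C12, C13 and C16 in one step, and the same ester that activated C9 in the key step activates it here.

**Ring A stereocentres (19 back to 10).** The C3–H, C4–CH3 and C5–H bonds are cut. The enone ester 12 gives ketone 14 by reductive methylation, which sets C5 and C4 together. Hydride then sets C3 (15). The C8 ketone is held as a dioxolane (12 from 11) through both operations. The C19 methyl ester is exchanged for allyl only after C3 is an alcohol (17), because demethylation at the ketone stage would create a β-keto acid. Acetylation (18) and ketal removal (19) follow. Enone 11 comes from dienone 10 by saturating only the C1=C2 bond.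

**Key disconnection (10 from 9).** The C9–C10 bond is cut. This opens ring B, removes the quaternary centre and rearomatizes ring A to the salicylate 9, which has no stereocentre. Cutting C5–C6 or C8–C9 instead would leave a chiral cyclohexane to be made first. The forward reaction must oxidize 9 by two electrons, bond the enol carbon C9 to the para carbon C10 rather than to C4 or through the enol oxygen, and choose one face of the arene.

**The precursor (9 from 1 and 5).** The C6–C7 bond is cut to benzylic bromide 4 and the dianion of tert-butyl acetoacetate (5), and the C10 methyl is traced to an aryl bromide (8 from 7) so that 4 has only one benzylic methyl to brominate. Bromide 4 comes from methyl 2-hydroxy-6-methylbenzoate (1) by ring bromination (2), silylation (3) and benzylic bromination. Ring bromination is done first, before any β-keto ester is present to compete for the electrophile.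

## Roads not taken

**Alternative 1:** The cut is the C3–C4 bond of ring A in a compound that already has ring B. The chiral-pool lactone A1, (+)-sclareolide, would be degraded to the 3,4-seco aldehyde A2, in which C4 is the α-carbon of a methacrylate and C3 an aldehyde. In the forward step [(Ph3P)CuH]6 would add hydride to the methacrylate CH2, and the copper enolate would close ring A by aldol addition to C3 to give hydroxy ester A3.
- Merits: C5, C9 and C10 come enantiopure from the chiral pool, the two-carbon stub on C9 and the C8 oxygen are in place, and no enantioselective step is needed. In absolute stereocontrol this road is safer than the chosen one.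
- Weak points: A1 has two methyl groups on C4 and no oxygen on C3. Reaching A2 therefore needs oxidation of an unactivated ring A methylene, ring cleavage and oxidation of one C4 methyl to the ester level. The reductive aldol must set C3 and C4 together, with the ester axial and the hydroxyl equatorial, out of four possible diastereomers, and nothing in A2 clearly enforces that. The chain must still be grown from C12 of A3.
- Comparison: against the safer absolute control, the chosen plan offers a ring A that arrives from 1 with O3 and C19 already differentiated, and C3, C4 and C5 each set by a reaction with a known directing effect of the C10 methyl.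

**Alternative 2:** The cuts are C1–C10 and C4–C5 of ring A. The cyclic dione A4, which is 2-methylcyclohexane-1,3-dione, and the vinyl β-keto ester A5, which is methyl 3-oxopent-4-enoate, would be joined by Michael addition at the methyl-bearing carbon of A4. A chiral secondary amine would then close ring A by aldol condensation onto one of the two enantiotopic ring carbonyls to give enedione A6.
- Merits: the amine-catalysed desymmetrizing annulation is among the best-precedented enantioselective ring constructions. It gives the same ring A enone ester that the chosen route uses for the reductive methylation, in one or two steps from A4, a bulk chemical. In steps to the first chiral bicycle and in reliability of the asymmetric step it is better than the chosen plan.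
- Weak points: A5 polymerizes readily. A6 has its ring B carbonyl on C9, not on C8, so the chain must be attached by carbonyl addition next to the quaternary C10, C8 must be introduced by a one-carbon homologation or carbonyl transposition, and the C9 stereocentre has no enolate handle.
- Comparison: against the shorter and safer start from A4, the chosen plan offers dienone 10 with a ketone on C8 for the methylene and a β-keto ester on C9 for the chain, exactly where they are needed.

**Alternative 3:** The cut is C8–C9 in ring B. Xanthate A7 is a fully substituted ring A cyclohexanone with a butynyl arm on C5 and the ketal-protected chain on a xanthate-bearing C9. With Bu3SnH it would give a secondary radical that adds 6-exo-dig to C8; the vinyl radical takes hydrogen to give ketal A8.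
- Merits: the exocyclic alkene is formed directly, so no ketone methylenation is needed. The complete chain skeleton is present, both C9 epimers of A7 converge on one radical, and A8 is only a few steps from 28. After its key step this road is shorter than the chosen one.
- Weak points: the difficulty moves into A7, whose three contiguous ring stereocentres (C4, C5, C10, two of them quaternary) must be made enantioselectively on a monocycle without the conformational guidance of a decalin. The 6-exo-dig closure of a hindered secondary radical next to a quaternary centre is slow enough for premature reduction and 1,5-hydrogen transfer to compete. C9 is set in a radical transition state, and tin is used stoichiometrically.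
- Comparison: against the shorter endgame the chosen plan offers a precursor (9) that is available in six routine steps and stereocentres introduced one at a time on a rigid bicycle.

Key step: step 7

## Conventions and assumptions

- Bicyclic compounds are numbered as labdanes: ring A = C1–C5, C10; ring B = C5–C10; C20 is the methyl on C10; C18 (methyl) and C19 (carboxyl carbon) are on C4. β is the face of the C10 methyl and α the opposite face. "Decalin" names use this numbering.
- ArI* is the C2-symmetric iodoarene (R,R)-2,2'-[(2-iodo-1,3-phenylene)bis(oxy)]bis(N-mesitylpropanamide), SMILES C[C@@H](Oc1cccc(O[C@H](C)C(=O)Nc2c(C)cc(C)cc2C)c1I)C(=O)Nc1c(C)cc(C)cc1C. Which antipode of ArI* leads to 10 has to be found by experiment; both are accessible from the two lactic esters.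
- Assumption: the β-keto esters 10, 11 and 19 are written as keto tautomers with the 9β (equatorial) ester. Their enol content and C9 epimer ratio do not matter, because C9 becomes quaternary in step 15 and is re-protonated in step 17.

## Route

Step 1
Reactants: 1 methyl 2-hydroxy-6-methylbenzoate
Product: 2 methyl 3-bromo-6-hydroxy-2-methylbenzoate
Conditions: NBS (1.0 equiv), MeCN, 0 °C to rt
Reagents that add atoms: N-bromosuccinimide, O=C1CCC(=O)N1Br
Why: Electrophilic aromatic bromination; the position para to OH and ortho to the methyl is the most activated and the least hindered by the hydrogen-bonded ester, and NBS in MeCN is para-selective for phenols.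

Step 2
Reactants: 2 methyl 3-bromo-6-hydroxy-2-methylbenzoate
Product: 3 methyl 3-bromo-6-[(tert-butyldimethylsilyl)oxy]-2-methylbenzoate
Conditions: TBSCl, imidazole, DMF, rt
Reagents that add atoms: tert-butyldimethylsilyl chloride, CC(C)(C)[Si](C)(C)Cl
Why: O-Silylation of the phenol; the silyl ether tolerates radical bromination, the enolate dianion and neutral cross-coupling, and keeps the ring from being brominated again.

Step 3
Reactants: 3 methyl 3-bromo-6-[(tert-butyldimethylsilyl)oxy]-2-methylbenzoate
Product: 4 methyl 3-bromo-2-(bromomethyl)-6-[(tert-butyldimethylsilyl)oxy]benzoate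
Conditions: NBS (1.05 equiv), AIBN (cat.), PhCF3, 85 °C
Reagents that add atoms: N-bromosuccinimide, O=C1CCC(=O)N1Br
Why: Wohl–Ziegler benzylic bromination; there is only one benzylic methyl, and the ring is deactivated toward ionic bromination by the bromine and the ester.

Step 4
Reactants: 4 methyl 3-bromo-2-(bromomethyl)-6-[(tert-butyldimethylsilyl)oxy]benzoate; 5 tert-butyl acetoacetate (tert-butyl 3-oxobutanoate)
Product: 7 methyl 3-bromo-2-(5-tert-butoxy-3,5-dioxopentyl)-6-[(tert-butyldimethylsilyl)oxy]benzoate, via acetoacetate dianion 6 (not isolated)
Conditions: 5, NaH, THF, 0 °C; n-BuLi, 0 °C; then 4, −78 to 0 °C; aq. NH4Cl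
Reagents that add atoms: none
Why: γ-Alkylation of an acetoacetate dianion; the more basic terminal carbanion displaces the benzylic bromide (SN2), while the aryl bromide, the doubly ortho-substituted methyl ester and the silyl ether are inert at these temperatures.

Step 5
Reactants: 7 methyl 3-bromo-2-(5-tert-butoxy-3,5-dioxopentyl)-6-[(tert-butyldimethylsilyl)oxy]benzoate
Product: 8 methyl 2-(5-tert-butoxy-3,5-dioxopentyl)-6-[(tert-butyldimethylsilyl)oxy]-3-methylbenzoate
Conditions: Me4Sn (3 equiv), PdCl2(PPh3)2 (5 mol%), DMF, 80 °C, sealed vessel
Reagents that add atoms: tetramethylstannane, C[Sn](C)(C)C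
Why: Stille methylation of the aryl bromide; the base-free conditions leave the β-keto ester protonated, so that enolate arylation by the arylpalladium intermediate should not compete.

Step 6
Reactants: 8 methyl 2-(5-tert-butoxy-3,5-dioxopentyl)-6-[(tert-butyldimethylsilyl)oxy]-3-methylbenzoate
Product: 9 methyl 2-(5-tert-butoxy-3,5-dioxopentyl)-6-hydroxy-3-methylbenzoate
Conditions: Bu4NF, AcOH, THF, 0 °C
Reagents that add atoms: none
Why: Fluoride desilylation of an aryl silyl ether; the acetic acid buffer protects the β-keto ester and the salicylate ester from basic fluoride.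

Step 7
Reactants: 9 methyl 2-(5-tert-butoxy-3,5-dioxopentyl)-6-hydroxy-3-methylbenzoate
Product: 10 1-tert-butyl 5-methyl (1R,8aR)-8a-methyl-2,6-dioxo-1,2,3,4,6,8a-hexahydronaphthalene-1,5-dicarboxylate (labdane numbering: 1,4-dien-3-one with the methyl ester on C4; 8-oxo; 9β-CO2t-Bu; 10β-CH3)
Conditions: ArI* (1.2 equiv), Bu4NBF4 (0.1 M), (CF3)2CHOH, glassy-carbon anode, Pt cathode, undivided cell, constant current, 2.2 F per mol ArI*, rt; then CH2Cl2, −40 °C, add 9
Reagents that add atoms: none
Why: Proposed new method: the anodically generated chiral aryl-λ3-iodane (trivalent iodine with two hexafluoroisopropoxy ligands) should exchange a ligand for the enol of the β-keto ester rather than for the hydrogen-bonded, ester-deactivated salicylate OH; the iodine-bound C9 is then electrophilic and is attacked by the phenol carbon C10, para to OH, with reductive loss of the iodoarene (trivalent to monovalent iodine) and of the phenolic proton, which leaves the cross-conjugated dienone, and a phenol-bound iodane attacked at C10 by the enol is a second path to the same product. The closest known reaction types are the racemic trivalent-iodine or anodic dearomatization of para-alkyl phenols by tethered carbon nucleophiles and the chiral-iodoarene-mediated dearomatizing spirocyclization of aryl-tethered 1,3-dicarbonyl compounds, and the anodic generation of such iodanes in (CF3)2CHOH for use outside the electrolysis is known as well. Ring B closes in a six-membered annulative mode, C9 adding to the arene carbon next to the tether (6-exo with respect to the C1=C10 π bond that is consumed). C10 is controlled by the lactamide arms of the mediator, which sit on the iodine bound at C9, one bond from the forming C9–C10 bond; C9 is an enolizable β-keto ester centre and should settle as the equatorial 9β ester under thermodynamic control. The step needs attack at C10 rather than at C4 or through the enol oxygen, and one face of the arene: C10 is para to oxygen and methyl-substituted whereas C4 carries the ester, the carbon-bound iodane path can form only a C–C bond, and making the oxidant before 9 is added at −40 °C keeps unselective direct anodic oxidation of the phenol out of the flask.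

Step 8
Reactants: 10 1-tert-butyl 5-methyl (1R,8aR)-8a-methyl-2,6-dioxo-1,2,3,4,6,8a-hexahydronaphthalene-1,5-dicarboxylate
Product: 11 1-tert-butyl 5-methyl (1R,8aR)-8a-methyl-2,6-dioxo-1,2,3,4,6,7,8,8a-octahydronaphthalene-1,5-dicarboxylate (labdane numbering: 4-en-3-one; 8-oxo; 9β-CO2t-Bu; 10β-CH3)
Conditions: H2 (1 atm), RhCl(PPh3)3 (5 mol%), benzene–EtOH, rt
Reagents that add atoms: none
Why: Homogeneous hydrogenation; RhCl(PPh3)3 reduces the disubstituted C1=C2 bond of cross-conjugated 1,4-dien-3-ones and leaves the tetrasubstituted, ester-bearing C4=C5 bond untouched.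

Step 9
Reactants: 11 1-tert-butyl 5-methyl (1R,8aR)-8a-methyl-2,6-dioxo-1,2,3,4,6,7,8,8a-octahydronaphthalene-1,5-dicarboxylate
Product: 12 methyl (C19) tert-butyl (C9) 8,8-(ethylenedioxy)-10β-methyl-3-oxodecal-4-ene-4,9β-dicarboxylate
Conditions: Me3SiOCH2CH2OSiMe3 (1.5 equiv), Me3SiOTf (5 mol%), CH2Cl2, −78 to −20 °C; pyridine quench
Reagents that add atoms: 1,2-bis(trimethylsilyloxy)ethane, C[Si](C)(C)OCCO[Si](C)(C)C
Why: Silyl-triflate-catalysed dioxolane formation; the saturated C8 ketone reacts while the conjugated, ester-flanked C3 ketone does not, and the low temperature spares the tert-butyl ester.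

Step 10
Reactants: 12 methyl (C19) tert-butyl (C9) 8,8-(ethylenedioxy)-10β-methyl-3-oxodecal-4-ene-4,9β-dicarboxylate
Product: 14 methyl (C19) tert-butyl (C9) 8,8-(ethylenedioxy)-4α,10β-dimethyl-3-oxo-5α-decalin-4β,9β-dicarboxylate, via lithium enolate 13 (not isolated)
Conditions: Li (2.2 equiv), NH3(l)–THF, t-BuOH (1.0 equiv), −78 °C; then MeI (5 equiv), −78 to −33 °C; aq. NH4Cl
Reagents that add atoms: iodomethane, CI
Why: Birch-type reductive alkylation of an α-carboalkoxy enone; C5 is protonated axially on the α face to give the trans ring fusion, and the β-keto ester enolate is methylated at C4 anti to the axial C10 methyl, which places CH3 α (equatorial) and CO2Me β (axial). The ketal and the non-conjugated tert-butyl ester are not reduced by a stoichiometric amount of lithium at −78 °C.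

Step 11
Reactants: 14 methyl (C19) tert-butyl (C9) 8,8-(ethylenedioxy)-4α,10β-dimethyl-3-oxo-5α-decalin-4β,9β-dicarboxylate
Product: 15 methyl (C19) tert-butyl (C9) 8,8-(ethylenedioxy)-3β-hydroxy-4α,10β-dimethyl-5α-decalin-4β,9β-dicarboxylate
Conditions: NaBH4, MeOH–THF, 0 °C
Reagents that add atoms: none
Why: Borohydride reduction of the only ketone; the small hydride attacks C3 axially from the α face, as in 4,4-disubstituted 3-oxo terpenoids, and gives the equatorial 3β alcohol.

Step 12
Reactants: 15 methyl (C19) tert-butyl (C9) 8,8-(ethylenedioxy)-3β-hydroxy-4α,10β-dimethyl-5α-decalin-4β,9β-dicarboxylate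
Product: 17 allyl (C19) tert-butyl (C9) 8,8-(ethylenedioxy)-3β-hydroxy-4α,10β-dimethyl-5α-decalin-4β,9β-dicarboxylate, via sodium carboxylate 16 (not isolated)
Conditions: NaSEt (4 equiv), DMF, 90 °C; then allyl bromide (6 equiv), rt
Reagents that add atoms: allyl bromide, C=CCBr
Why: SN2 dealkylation of a hindered methyl ester by thiolate at the O-methyl carbon, where the shielding of the axial carbonyl does not matter and where a tert-butyl ester cannot react, followed by O-alkylation of the carboxylate in the same flask. It is done after step 11 so that no β-keto acid can form.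

Step 13
Reactants: 17 allyl (C19) tert-butyl (C9) 8,8-(ethylenedioxy)-3β-hydroxy-4α,10β-dimethyl-5α-decalin-4β,9β-dicarboxylate
Product: 18 allyl (C19) tert-butyl (C9) 3β-acetoxy-8,8-(ethylenedioxy)-4α,10β-dimethyl-5α-decalin-4β,9β-dicarboxylate
Conditions: Ac2O, DMAP (cat.), pyridine, rt
Reagents that add atoms: acetic anhydride, CC(=O)OC(C)=O
Why: DMAP-catalysed acylation of the equatorial secondary alcohol; C4 is quaternary, so the β-acetoxy ester cannot eliminate later.

Step 14
Reactants: 18 allyl (C19) tert-butyl (C9) 3β-acetoxy-8,8-(ethylenedioxy)-4α,10β-dimethyl-5α-decalin-4β,9β-dicarboxylate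
Product: 19 allyl (C19) tert-butyl (C9) 3β-acetoxy-4α,10β-dimethyl-8-oxo-5α-decalin-4β,9β-dicarboxylate
Conditions: pyridinium p-toluenesulfonate (0.2 equiv), acetone–H2O (10:1), 55 °C
Reagents that add atoms: water, O
Why: Mild acid-catalysed ketal hydrolysis; the weak acid should leave the tert-butyl ester, the acetate and the allyl ester intact and return the β-keto ester.

Step 15
Reactants: 19 allyl (C19) tert-butyl (C9) 3β-acetoxy-4α,10β-dimethyl-8-oxo-5α-decalin-4β,9β-dicarboxylate; 20 methyl vinyl ketone (but-3-en-2-one)
Product: 21 allyl (C19) tert-butyl (C9) 3β-acetoxy-4α,10β-dimethyl-8-oxo-9α-(3-oxobutyl)-5α-decalin-4β,9β-dicarboxylate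
Conditions: 20 (3 equiv), DBU (0.2 equiv), MeCN, rt
Reagents that add atoms: none
Why: Michael addition of a cyclic β-keto ester; 2-oxocycloalkanecarboxylates are the classical donors toward this acceptor, and catalytic amine base at rt should stop at the Michael stage. Attack is expected from the α face, anti to the C10 methyl, and the C9 configuration is erased in step 17.

Step 16
Reactants: 21 allyl (C19) tert-butyl (C9) 3β-acetoxy-4α,10β-dimethyl-8-oxo-9α-(3-oxobutyl)-5α-decalin-4β,9β-dicarboxylate; 22 allyl (diethoxyphosphoryl)acetate
Product: 24 allyl (C19) tert-butyl (C9) 3β-acetoxy-9α-[(3E)-5-(allyloxy)-3-methyl-5-oxopent-3-enyl]-4α,10β-dimethyl-8-oxo-5α-decalin-4β,9β-dicarboxylate, via phosphonate carbanion 23 (not isolated)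
Conditions: 22 (1.6 equiv), NaH (1.5 equiv), THF, 0 °C; then 21, 0 to 40 °C
Reagents that add atoms: none
Why: Horner–Wadsworth–Emmons olefination of the methyl ketone; the C8 ketone is flanked by the quaternary C9, so it is too hindered to react and cannot enolize toward C9. The stabilized phosphonate anion is a weak base, which should keep aldol closure of the 1,5-diketone slower than olefination. The E isomer should predominate, as is usual for methyl ketones of this type, and the Z isomer is removed by chromatography.

Step 17
Reactants: 24 allyl (C19) tert-butyl (C9) 3β-acetoxy-9α-[(3E)-5-(allyloxy)-3-methyl-5-oxopent-3-enyl]-4α,10β-dimethyl-8-oxo-5α-decalin-4β,9β-dicarboxylate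
Product: 26 diallyl 3β-acetoxy-8-oxo-17-norlabd-13E-ene-15,19-dioate, via β-keto acid 25 (not isolated)
Conditions: CF3CO2H–CH2Cl2 (1:4), 0 °C to rt; evaporate; toluene, 80 °C
Reagents that add atoms: none
Why: Acidolysis of the tert-butyl ester and thermal decarboxylation of the β-keto acid through its enol; ketonization should protonate C9 on the α face, anti to the C10 methyl, giving the equatorial 9β chain, which is also expected to be the more stable epimer. Any 9-epimer can be equilibrated with DBU and recycled.

Step 18
Reactants: 26 diallyl 3β-acetoxy-8-oxo-17-norlabd-13E-ene-15,19-dioate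
Product: 27 diallyl 3β-acetoxylabda-8(17),13E-diene-15,19-dioate
Conditions: Zn, CH2Br2, TiCl4, THF (reagent aged at 5 °C); then 26, CH2Cl2, 0 °C to rt
Reagents that add atoms: dibromomethane, BrCBr
Why: Takai–Lombardo methylenation; the zinc–titanium methylene reagent is non-basic, so it should not epimerize C9 or deconjugate the enoate, and it reacts with ketones in the presence of esters.

Step 19
Reactants: 27 diallyl 3β-acetoxylabda-8(17),13E-diene-15,19-dioate
Product: 28 3β-acetoxylabda-8(17),13E-diene-15,19-dioic acid (3β-acetoxy-agathic acid)
Conditions: Pd(PPh3)4 (5 mol%), morpholine (10 equiv), THF, rt; dilute aq. citric acid work-up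
Reagents that add atoms: none
Why: Tsuji–Trost deallylation; zerovalent palladium ionizes both allyl esters at the allyl carbon, independent of the hindrance at C19, and morpholine traps the π-allyl fragment. Neither acid nor hydroxide is present, so the acetate and both alkenes are untouched.

## Compound list

1 | methyl 2-hydroxy-6-methylbenzoate | Cc1cccc(O)c1C(=O)OC | starting material
2 | methyl 3-bromo-6-hydroxy-2-methylbenzoate | COC(=O)c1c(O)ccc(Br)c1C | intermediate
3 | methyl 3-bromo-6-[(tert-butyldimethylsilyl)oxy]-2-methylbenzoate | COC(=O)c1c(O[Si](C)(C)C(C)(C)C)ccc(Br)c1C | intermediate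
4 | methyl 3-bromo-2-(bromomethyl)-6-[(tert-butyldimethylsilyl)oxy]benzoate | COC(=O)c1c(O[Si](C)(C)C(C)(C)C)ccc(Br)c1CBr | intermediate
5 | tert-butyl acetoacetate | CC(=O)CC(=O)OC(C)(C)C | starting material
6 | sodium lithium dianion of tert-butyl acetoacetate (not isolated) | [Na+].[Li+].[CH2-]C(=O)[CH-]C(=O)OC(C)(C)C | intermediate
7 | methyl 3-bromo-2-(5-tert-butoxy-3,5-dioxopentyl)-6-[(tert-butyldimethylsilyl)oxy]benzoate | COC(=O)c1c(O[Si](C)(C)C(C)(C)C)ccc(Br)c1CCC(=O)CC(=O)OC(C)(C)C | intermediate
8 | methyl 2-(5-tert-butoxy-3,5-dioxopentyl)-6-[(tert-butyldimethylsilyl)oxy]-3-methylbenzoate | COC(=O)c1c(O[Si](C)(C)C(C)(C)C)ccc(C)c1CCC(=O)CC(=O)OC(C)(C)C | intermediate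
9 | methyl 2-(5-tert-butoxy-3,5-dioxopentyl)-6-hydroxy-3-methylbenzoate | COC(=O)c1c(O)ccc(C)c1CCC(=O)CC(=O)OC(C)(C)C | intermediate
10 | 1-tert-butyl 5-methyl (1R,8aR)-8a-methyl-2,6-dioxo-1,2,3,4,6,8a-hexahydronaphthalene-1,5-dicarboxylate | COC(=O)C1=C2CCC(=O)[C@H](C(=O)OC(C)(C)C)[C@@]2(C)C=CC1=O | intermediate
11 | 1-tert-butyl 5-methyl (1R,8aR)-8a-methyl-2,6-dioxo-1,2,3,4,6,7,8,8a-octahydronaphthalene-1,5-dicarboxylate | COC(=O)C1=C2CCC(=O)[C@H](C(=O)OC(C)(C)C)[C@@]2(C)CCC1=O | intermediate
12 | methyl (C19) tert-butyl (C9) 8,8-(ethylenedioxy)-10β-methyl-3-oxodecal-4-ene-4,9β-dicarboxylate | COC(=O)C1=C2CCC3(OCCO3)[C@H](C(=O)OC(C)(C)C)[C@@]2(C)CCC1=O | intermediate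
13 | lithium enolate of 14 before methylation (C3–O–Li, C3=C4, 5α-H; not isolated) | [Li+].[O-]C1=C(C(=O)OC)[C@@H]2CCC3(OCCO3)[C@H](C(=O)OC(C)(C)C)[C@@]2(C)CC1 | intermediate
14 | methyl (C19) tert-butyl (C9) 8,8-(ethylenedioxy)-4α,10β-dimethyl-3-oxo-5α-decalin-4β,9β-dicarboxylate | O1CCOC12CC[C@@H]3[C@](C)(CCC(=O)[C@]3(C)C(=O)OC)[C@H]2C(=O)OC(C)(C)C | intermediate
15 | methyl (C19) tert-butyl (C9) 8,8-(ethylenedioxy)-3β-hydroxy-4α,10β-dimethyl-5α-decalin-4β,9β-dicarboxylate | O1CCOC12CC[C@@H]3[C@](C)(CC[C@H](O)[C@]3(C)C(=O)OC)[C@H]2C(=O)OC(C)(C)C | intermediate
16 | sodium 9β-(tert-butoxycarbonyl)-8,8-(ethylenedioxy)-3β-hydroxy-4α,10β-dimethyl-5α-decalin-4β-carboxylate (not isolated) | [Na+].O1CCOC12CC[C@@H]3[C@](C)(CC[C@H](O)[C@]3(C)C(=O)[O-])[C@H]2C(=O)OC(C)(C)C | intermediate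
17 | allyl (C19) tert-butyl (C9) 8,8-(ethylenedioxy)-3β-hydroxy-4α,10β-dimethyl-5α-decalin-4β,9β-dicarboxylate | O1CCOC12CC[C@@H]3[C@](C)(CC[C@H](O)[C@]3(C)C(=O)OCC=C)[C@H]2C(=O)OC(C)(C)C | intermediate
18 | allyl (C19) tert-butyl (C9) 3β-acetoxy-8,8-(ethylenedioxy)-4α,10β-dimethyl-5α-decalin-4β,9β-dicarboxylate | O1CCOC12CC[C@@H]3[C@](C)(CC[C@H](OC(C)=O)[C@]3(C)C(=O)OCC=C)[C@H]2C(=O)OC(C)(C)C | intermediate
19 | allyl (C19) tert-butyl (C9) 3β-acetoxy-4α,10β-dimethyl-8-oxo-5α-decalin-4β,9β-dicarboxylate | O=C1CC[C@@H]2[C@](C)(CC[C@H](OC(C)=O)[C@]2(C)C(=O)OCC=C)[C@H]1C(=O)OC(C)(C)C | intermediate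
20 | methyl vinyl ketone | C=CC(C)=O | starting material
21 | allyl (C19) tert-butyl (C9) 3β-acetoxy-4α,10β-dimethyl-8-oxo-9α-(3-oxobutyl)-5α-decalin-4β,9β-dicarboxylate | O=C1CC[C@@H]2[C@](C)(CC[C@H](OC(C)=O)[C@]2(C)C(=O)OCC=C)[C@@]1(CCC(C)=O)C(=O)OC(C)(C)C | intermediate
22 | allyl (diethoxyphosphoryl)acetate | C=CCOC(=O)CP(=O)(OCC)OCC | starting material
23 | sodium salt of the carbanion of 22 (not isolated) | [Na+].C=CCOC(=O)[CH-]P(=O)(OCC)OCC | intermediate
24 | allyl (C19) tert-butyl (C9) 3β-acetoxy-9α-[(3E)-5-(allyloxy)-3-methyl-5-oxopent-3-enyl]-4α,10β-dimethyl-8-oxo-5α-decalin-4β,9β-dicarboxylate | O=C1CC[C@@H]2[C@](C)(CC[C@H](OC(C)=O)[C@]2(C)C(=O)OCC=C)[C@@]1(CC/C(C)=C/C(=O)OCC=C)C(=O)OC(C)(C)C | intermediate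
25 | 9β-carboxylic acid corresponding to 24 (β-keto acid; not isolated) | O=C1CC[C@@H]2[C@](C)(CC[C@H](OC(C)=O)[C@]2(C)C(=O)OCC=C)[C@@]1(CC/C(C)=C/C(=O)OCC=C)C(=O)O | intermediate
26 | diallyl 3β-acetoxy-8-oxo-17-norlabd-13E-ene-15,19-dioate | O=C1CC[C@@H]2[C@](C)(CC[C@H](OC(C)=O)[C@]2(C)C(=O)OCC=C)[C@H]1CC/C(C)=C/C(=O)OCC=C | intermediate
27 | diallyl 3β-acetoxylabda-8(17),13E-diene-15,19-dioate | C=C1CC[C@@H]2[C@](C)(CC[C@H](OC(C)=O)[C@]2(C)C(=O)OCC=C)[C@H]1CC/C(C)=C/C(=O)OCC=C | intermediate
28 | 3β-acetoxylabda-8(17),13E-diene-15,19-dioic acid (3β-acetoxy-agathic acid) | C=C1CC[C@@H]2[C@](C)(CC[C@H](OC(C)=O)[C@]2(C)C(=O)O)[C@H]1CC/C(C)=C/C(=O)O | target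

## Step count and least certain steps

Total step count: 19. Longest linear sequence: 19 steps from 1 (5, 20 and 22 are commercial and enter directly).

**Step 7 (key step, proposed new method).** The most likely failure is poor facial selectivity at C10. It would arise if part of the material reacts through a free phenoxonium ion, in which the mediator has already left, or if the iodane binds the phenol oxygen, far from the forming bond. Bonding through the enol oxygen to give a cyclic enol ether, and loss of a proton from the C10 methyl to a quinone methide, are further possible diversions.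

Fallback with known chemistry, setting out from 9 and returning at 10:
- Stoichiometric achiral PhI(OAc)2 in (CF3)2CHOH at 0 °C effects the racemic trivalent-iodine dearomatization by the tethered carbon nucleophile and gives 10 together with its enantiomer F1.
- The mixture is condensed at the C8 ketone with (S)-1-phenylethylamine (cat. AcOH, toluene, molecular sieves). Because C9 becomes trigonal, this gives only two diastereomeric products, the enamino ester F2 from 10 and the enamino ester F3 from F1, which differ at C10 alone and are separated by chromatography or crystallization.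
- Hydrolysis of F2 with aqueous oxalic acid in THF returns enantiopure 10.

**Step 15.** The new bond joins two fully substituted carbons (C9 next to C10), so slow addition, reversal of the addition or diversion into the aldol closure of the 1,5-diketone are the likely problems. Fallback from 19, returning at 21: conjugate addition to but-3-yn-2-one, a slimmer and more electrophilic acceptor (cat. DBU), gives enone F4, and chemoselective conjugate reduction of its side-chain enone with [(Ph3P)CuH]6 (benzene, rt) gives 21.

**Step 10.** Incomplete facial selectivity in the C4 methylation, O-methylation, or proton transfer between enolates before alkylation would lower the yield of the single diastereomer. Fallback from 12, returning at 14: deconjugative methylation of the extended enolate (t-BuOK, t-BuOH–THF, MeI) places the methyl on C4 anti to the C10 methyl and moves the alkene to C5=C6, giving the β,γ-unsaturated keto ester F5. Hydrogenation (H2, Pd/C, EtOAc) from the α face, the β face being blocked by the C10 methyl and the axial C4 ester, then sets the 5α hydrogen and gives 14.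

**Step 18.** The C8 ketone is hindered by the chain on C9 and the syn-axial C10 methyl, so slow methylenation is possible, and forcing it could epimerize C9. Fallback from 26, returning at 27: a two-stage Peterson olefination. Me3SiCH2Li with CeCl3 (THF, −78 °C) adds to the ketone without enolization and in preference to the esters, giving β-hydroxysilane F6, and HF·pyridine in MeCN at 0 °C eliminates it to 27.

**Step 5.** Cyclization of the arylpalladium intermediate onto the β-keto ester (enolate arylation forming a six-membered ring), or sluggish coupling of the electron-rich ortho-substituted bromide, could take material away. Fallback from 4, returning at 8: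
- The β-keto ester is carried in masked form. The lithium dienolate of 2,2,6-trimethyl-4H-1,3-dioxin-4-one (lithium diisopropylamide, THF–DMPU, −78 °C) is alkylated by 4 to give dioxinone F7.
- Suzuki methylation (trimethylboroxine, Pd(dppf)Cl2, K2CO3, dioxane, 90 °C) gives the methylated dioxinone F8, which has no acidic methylene.
- Thermolysis in toluene at 110 °C with t-BuOH traps the acylketene as the tert-butyl β-keto ester 8.

## Further compounds

F1 | step 7 | enantiomer of 10, 1-tert-butyl 5-methyl (1S,8aS)-8a-methyl-2,6-dioxo-1,2,3,4,6,8a-hexahydronaphthalene-1,5-dicarboxylate | COC(=O)C1=C2CCC(=O)[C@@H](C(=O)OC(C)(C)C)[C@]2(C)C=CC1=O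
F2 | step 7 | enamino ester of 10 with (S)-1-phenylethylamine (C8–NH, C8=C9; 10β-CH3 as in 10) | COC(=O)C1=C2CCC(N[C@@H](C)c3ccccc3)=C(C(=O)OC(C)(C)C)[C@@]2(C)C=CC1=O
F3 | step 7 | enamino ester of F1 with (S)-1-phenylethylamine (C10 epimer of F2) | COC(=O)C1=C2CCC(N[C@@H](C)c3ccccc3)=C(C(=O)OC(C)(C)C)[C@]2(C)C=CC1=O
F4 | step 15 | allyl (C19) tert-butyl (C9) 3β-acetoxy-4α,10β-dimethyl-8-oxo-9α-[(1E)-3-oxobut-1-enyl]-5α-decalin-4β,9β-dicarboxylate | O=C1CC[C@@H]2[C@](C)(CC[C@H](OC(C)=O)[C@]2(C)C(=O)OCC=C)[C@@]1(/C=C/C(C)=O)C(=O)OC(C)(C)C
F5 | step 10 | methyl (C19) tert-butyl (C9) 8,8-(ethylenedioxy)-4α,10β-dimethyl-3-oxodecal-5-ene-4β,9β-dicarboxylate | O1CCOC12CC=C3[C@](C)(CCC(=O)[C@]3(C)C(=O)OC)[C@H]2C(=O)OC(C)(C)C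
F6 | step 18 | diallyl 3β-acetoxy-8β-hydroxy-8α-[(trimethylsilyl)methyl]-17-norlabd-13E-ene-15,19-dioate | C[Si](C)(C)C[C@]1(O)CC[C@@H]2[C@](C)(CC[C@H](OC(C)=O)[C@]2(C)C(=O)OCC=C)[C@H]1CC/C(C)=C/C(=O)OCC=C
F7 | step 5 | methyl 3-bromo-6-[(tert-butyldimethylsilyl)oxy]-2-[2-(2,2-dimethyl-4-oxo-4H-1,3-dioxin-6-yl)ethyl]benzoate | COC(=O)c1c(O[Si](C)(C)C(C)(C)C)ccc(Br)c1CCC1=CC(=O)OC(C)(C)O1
F8 | step 5 | methyl 6-[(tert-butyldimethylsilyl)oxy]-2-[2-(2,2-dimethyl-4-oxo-4H-1,3-dioxin-6-yl)ethyl]-3-methylbenzoate | COC(=O)c1c(O[Si](C)(C)C(C)(C)C)ccc(C)c1CCC1=CC(=O)OC(C)(C)O1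
A1 | alternative 1 | (+)-sclareolide | C[C@]12CCCC([C@@H]1CC[C@@]3([C@@H]2CC(=O)O3)C)(C)C
A2 | alternative 1 | 3,4-seco aldehyde: methyl 2-[(1R,2R,3S)-type ring B unit]acrylate with C3 aldehyde, 8(17)-ene and C12 silyl ether (5α-H, 9β chain, 10β-CH3) | C=C1CC[C@@H](C(=C)C(=O)OC)[C@](C)(CCC=O)[C@H]1CCO[Si](C)(C)C(C)(C)C
A3 | alternative 1 | methyl 12-[(tert-butyldimethylsilyl)oxy]-3β-hydroxy-13,14,15,16-tetranorlabd-8(17)-en-19-oate | C=C1CC[C@@H]2[C@](C)(CC[C@H](O)[C@]2(C)C(=O)OC)[C@H]1CCO[Si](C)(C)C(C)(C)C
A4 | alternative 2 | 2-methylcyclohexane-1,3-dione | CC1C(=O)CCCC1=O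
A5 | alternative 2 | methyl 3-oxopent-4-enoate | COC(=O)CC(=O)C=C
A6 | alternative 2 | bicyclic enedione with C4 methyl ester on the C4=C5 alkene, C3 and C9 ketones and 10β-CH3 | COC(=O)C1=C2CCCC(=O)[C@@]2(C)CCC1=O
A7 | alternative 3 | ring A cyclohexanone with C3 ketone, 4α-CH3, 4β-CO2Me, but-3-ynyl on C5 and, on C10, a methyl and the C9 xanthate chain with ketal-protected C13 (C9 epimers) | C#CCC[C@@H]1[C@](C)(CCC(=O)[C@]1(C)C(=O)OC)C(OC(=S)SC)CCC2(C)OCCO2
A8 | alternative 3 | methyl 13,13-(ethylenedioxy)-3-oxo-14,15-dinorlabd-8(17)-en-19-oate | C=C1CC[C@@H]2[C@](C)(CCC(=O)[C@]2(C)C(=O)OC)[C@H]1CCC3(C)OCCO3
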